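**Overview**
Cuts: in the central ring, first the bond between the acyl-bearing carbon and the C-OH carbon flanked by side chain and acyl group (Claisen), then the bond between the other C-OH carbon and the ring CH (gamma-acylation). Outside the ring: the stereocentre-to-ring bond (allylic alkylation of a malonate), the styryl C=C (cross-metathesis), the chalcone C=C (aldol condensation) and the aryl-CH2 bond of the tether (Grignard coupling).
Enabling feature: the pentasubstituted central benzene ring, read around as C-OMe, CH, C-OH, C-alkyl, C-OH, C-acyl, is a 1,3,5-trioxygenated polyketide ring with one oxygen methylated. Its six carbons map one by one onto an enol methyl ether carbon, a methylene, a ketone, a malonyl CH, an ester carbonyl and a vinylic CH next to the cinnamoyl ketone of an open chain.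
Forward order: the three 4-oxyphenyl rings are bought. The aryl-heptenyl carbonate is assembled, the malonate and then the styryl arm are attached, and the malonyl chloride is joined to a methoxy dienone. The central ring, the only ring made, closes in the penultimate step, before desilylation.
Stereochemistry: the single (R) centre is set by an iridium-phosphoramidite-catalysed, branched-selective allylic alkylation and is never alpha to a carbonyl afterwards. The E-styrene comes from cross-metathesis and the E-enone from aldol addition and elimination.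

Key step: step 16

Assumption: the (Sa,S,S) enantiomer of ligand L, O,O'-(1,1'-binaphthalene-2,2'-diyl) N,N-bis[1-(2-methoxyphenyl)ethyl]phosphoramidite, is taken as the one that leads to the (R) centre. The sense of induction is to be confirmed on the first batch of 11, and the equally available mirror-image ligand is used if the opposite is found.
Notation: TIPS = triisopropylsilyl; C1 to C9 in compounds 25 to 27 follow the nonadienoate numbering of 25.

**Step 1**
Reactants: 1 4-bromophenol
Product: 2 (4-bromophenoxy)triisopropylsilane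
Conditions: TIPSCl, imidazole, DMF, rt
Reagents that add atoms: triisopropylsilyl chloride, CC(C)[Si](Cl)(C(C)C)C(C)C
Why: Imidazole-promoted O-silylation of a phenol is routine, and the hindered TIPS ether should withstand the Grignard, hydride, amide and alkoxide reagents that follow.

**Step 2**
Reactants: 2 (4-bromophenoxy)triisopropylsilane; 3 6-bromohex-1-ene
Product: 5 6-[4-(triisopropylsilyloxy)phenyl]hex-1-ene, via arylmagnesium bromide 4 (not isolated)
Conditions: Mg, THF, reflux; then 3, Li2CuCl4 (3 mol %), THF, 0 °C to rt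
Reagents that add atoms: magnesium, [Mg] (kept only in intermediate 4)
Why: A Kochi-type copper-catalysed coupling of an aryl Grignard reagent with a primary alkyl bromide forms the aryl-CH2 bond and leaves the remote terminal alkene untouched.

**Step 3**
Reactants: 5 6-[4-(triisopropylsilyloxy)phenyl]hex-1-ene; 6 methyl acrylate
Product: 7 methyl (E)-7-[4-(triisopropylsilyloxy)phenyl]hept-2-enoate
Conditions: second-generation Hoveyda-Grubbs catalyst [RuCl2(H2IMes)(=CH-C6H4-2-OiPr)] (2 mol %), 6 (3 equiv), CH2Cl2, 40 °C
Reagents that add atoms: none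
Why: Olefin cross-metathesis of an unhindered terminal alkene with an electron-poor acrylate is selective for the cross product and should deliver the E-enoate under thermodynamic control.

**Step 4**
Reactants: 7 methyl (E)-7-[4-(triisopropylsilyloxy)phenyl]hept-2-enoate
Product: 8 (E)-7-[4-(triisopropylsilyloxy)phenyl]hept-2-en-1-ol
Conditions: i-Bu2AlH (2.3 equiv), CH2Cl2, -78 °C; aq. potassium sodium tartrate
Reagents that add atoms: none
Why: DIBAL-H reduces an enoate in the 1,2-sense to the allylic alcohol without changing the alkene geometry or the aryl silyl ether.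

**Step 5**
Reactants: 8 (E)-7-[4-(triisopropylsilyloxy)phenyl]hept-2-en-1-ol
Product: 9 (E)-7-[4-(triisopropylsilyloxy)phenyl]hept-2-enyl methyl carbonate
Conditions: ClCO2Me, pyridine, CH2Cl2, 0 °C
Reagents that add atoms: methyl chloroformate, COC(=O)Cl
Why: Acylation of a primary alcohol with a chloroformate is routine and installs the leaving group that later releases its own base (methoxide) on ionisation.

**Step 6**
Reactants: 9 (E)-7-[4-(triisopropylsilyloxy)phenyl]hept-2-enyl methyl carbonate; 10 tert-butyl methyl malonate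
Product: 11 tert-butyl methyl 2-[(3R)-7-[4-(triisopropylsilyloxy)phenyl]hept-1-en-3-yl]malonate (both epimers at the malonate carbon)
Conditions: [Ir(cod)Cl]2 (2 mol %), (Sa,S,S)-L (4 mol %), 1,5,7-triazabicyclo[4.4.0]dec-5-ene (8 mol %), THF, rt; then 9, 10 (1.3 equiv), rt to 50 °C
Reagents that add atoms: none
Why: In this iridium-catalysed asymmetric allylic alkylation the cyclometalated iridium-phosphoramidite complex ionises the linear E-carbonate, the released methoxide deprotonates the malonate, and the soft nucleophile attacks the substituted allyl terminus anti to the metal on the face left open by the ligand, which sets the (R) centre while the malonate carbon forms as an inconsequential mixture of epimers.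

**Step 7**
Reactants: 12 4-hydroxybenzaldehyde
Product: 13 4-(triisopropylsilyloxy)benzaldehyde
Conditions: TIPSCl, imidazole, DMF, rt
Reagents that add atoms: triisopropylsilyl chloride, CC(C)[Si](Cl)(C(C)C)C(C)C
Why: The same routine phenol silylation gives one aldehyde that serves both the styrene and the dienone branch.

**Step 8**
Reactants: 13 4-(triisopropylsilyloxy)benzaldehyde
Product: 14 4-(triisopropylsilyloxy)styrene
Conditions: Ph3PCH3Br, KOt-Bu, THF, 0 °C to rt
Reagents that add atoms: methyltriphenylphosphonium bromide, C[P+](c1ccccc1)(c1ccccc1)c1ccccc1.[Br-]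
Why: Wittig methylenation of a non-enolisable aromatic aldehyde is reliable and compatible with the aryl TIPS ether.

**Step 9**
Reactants: 11 tert-butyl methyl 2-[(3R)-7-[4-(triisopropylsilyloxy)phenyl]hept-1-en-3-yl]malonate; 14 4-(triisopropylsilyloxy)styrene
Product: 15 tert-butyl methyl 2-[(1E,3R)-1,7-bis[4-(triisopropylsilyloxy)phenyl]hept-1-en-3-yl]malonate
Conditions: second-generation Hoveyda-Grubbs catalyst [RuCl2(H2IMes)(=CH-C6H4-2-OiPr)] (5 mol %), 14 (3 equiv), CH2Cl2, 40 °C
Reagents that add atoms: none
Why: Olefin cross-metathesis between a slowly reacting, allylically branched terminal alkene and an excess of a readily exchanging styrene should favour the cross product, and the conjugated aryl alkene forms as the E isomer without touching the adjacent stereocentre.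

**Step 10**
Reactants: 15 tert-butyl methyl 2-[(1E,3R)-1,7-bis[4-(triisopropylsilyloxy)phenyl]hept-1-en-3-yl]malonate
Product: 17 2-[(1E,3R)-1,7-bis[4-(triisopropylsilyloxy)phenyl]hept-1-en-3-yl]malonic acid monomethyl ester, via trimethylsilyl ester 16 (not isolated)
Conditions: TMSOTf (2 equiv), 2,6-lutidine (3 equiv), CH2Cl2, 0 °C to rt; then aq. NaH2PO4
Reagents that add atoms: trimethylsilyl trifluoromethanesulfonate, C[Si](C)(C)OS(=O)(=O)C(F)(F)F (silyl group kept only in intermediate 16)
Why: Silyl-triflate-mediated cleavage of a tert-butyl ester by loss of isobutene is selective over the methyl ester, and the lutidine buffer protects the acid-sensitive 4-silyloxystyrene and the aryl TIPS ethers.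

**Step 11**
Reactants: 17 2-[(1E,3R)-1,7-bis[4-(triisopropylsilyloxy)phenyl]hept-1-en-3-yl]malonic acid monomethyl ester
Product: 18 methyl 2-(chlorocarbonyl)-2-[(1E,3R)-1,7-bis[4-(triisopropylsilyloxy)phenyl]hept-1-en-3-yl]acetate (crude, used at once)
Conditions: 1-chloro-N,N,2-trimethylprop-1-en-1-amine (1.1 equiv), CH2Cl2, 0 °C to rt; concentrate
Reagents that add atoms: Ghosez reagent (1-chloro-N,N,2-trimethylprop-1-en-1-amine), CC(C)=C(Cl)N(C)C
Why: Acid chloride formation with the Ghosez reagent runs under neutral conditions without free HCl or heat, so the electron-rich styrene, the silyl ethers and the decarboxylation-prone half-malonate should all survive.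

**Step 12**
Reactants: 13 4-(triisopropylsilyloxy)benzaldehyde; 19 (E)-4-methoxypent-3-en-2-one
Product: 21 (E)-1-hydroxy-5-methoxy-1-[4-(triisopropylsilyloxy)phenyl]hex-4-en-3-one (racemic), via lithium enolate 20 (not isolated)
Conditions: 19, LiN(i-Pr)2, THF, -78 °C; then 13; AcOH, -78 °C
Reagents that add atoms: lithium diisopropylamide, CC(C)N([Li])C(C)C (lithium kept only in intermediate 20)
Why: Kinetic deprotonation of a beta-alkoxy enone with LDA occurs at the alpha-prime acetyl methyl, and the directed aldol addition to the non-enolisable aldehyde gives a carbinol whose stereocentre is erased in the next step.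

**Step 13**
Reactants: 21 (E)-1-hydroxy-5-methoxy-1-[4-(triisopropylsilyloxy)phenyl]hex-4-en-3-one
Product: 23 (1E,4E)-5-methoxy-1-[4-(triisopropylsilyloxy)phenyl]hexa-1,4-dien-3-one, via benzylic mesylate 22 (not isolated)
Conditions: MsCl (1.2 equiv), Et3N (3 equiv), CH2Cl2, 0 °C to rt
Reagents that add atoms: methanesulfonyl chloride, CS(=O)(=O)Cl (kept only in intermediate 22)
Why: Mesylation of a beta-hydroxy ketone followed by E1cB elimination gives the conjugated E-enone under mild basic conditions that leave the enol methyl ether alone.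

**Step 14**
Reactants: 23 (1E,4E)-5-methoxy-1-[4-(triisopropylsilyloxy)phenyl]hexa-1,4-dien-3-one
Product: 24 (5E)-2-methoxy-4-(trimethylsilyloxy)-6-[4-(triisopropylsilyloxy)phenyl]hexa-1,3,5-triene (geometry of the new enol double bond of no consequence; crude)
Conditions: TMSOTf, Et3N, Et2O, 0 °C; pentane extraction
Reagents that add atoms: trimethylsilyl trifluoromethanesulfonate, C[Si](C)(C)OS(=O)(=O)C(F)(F)F
Why: In this soft enolisation, O-silylation of the carbonyl acidifies the gamma-methyl, which carries the only removable protons because the cinnamoyl side has none, so a single silyl dienol ether should form.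

**Step 15**
Reactants: 18 methyl 2-(chlorocarbonyl)-2-[(1E,3R)-1,7-bis[4-(triisopropylsilyloxy)phenyl]hept-1-en-3-yl]acetate; 24 (5E)-2-methoxy-4-(trimethylsilyloxy)-6-[4-(triisopropylsilyloxy)phenyl]hexa-1,3,5-triene
Product: 25 methyl (5E,8E)-2-[(1E,3R)-1,7-bis[4-(triisopropylsilyloxy)phenyl]hept-1-en-3-yl]-5-methoxy-3,7-dioxo-9-[4-(triisopropylsilyloxy)phenyl]nona-5,8-dienoate (epimers at C2)
Conditions: CH2Cl2, -78 °C to rt; aq. NaHCO3
Reagents that add atoms: none
Why: In this vinylogous Mukaiyama-type C-acylation, 1,3-dioxygenated silyl dienol ethers are known to take up acid chlorides, methyl malonyl chloride included, at the terminal carbon where both oxygen donors reinforce each other, and the base-free medium avoids dehydrochlorination of 18 to a ketene.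

**Step 16**
Reactants: 25 methyl (5E,8E)-2-[(1E,3R)-1,7-bis[4-(triisopropylsilyloxy)phenyl]hept-1-en-3-yl]-5-methoxy-3,7-dioxo-9-[4-(triisopropylsilyloxy)phenyl]nona-5,8-dienoate
Product: 28 tris-TIPS derivative of the target, via potassium trienolate 26 (not isolated), via cyclohexenedione tautomer 27 (not isolated)
Conditions: KOt-Bu (1.2 equiv), THF/t-BuOH (10:1), 0 °C to rt; AcOH, 0 °C
Reagents that add atoms: potassium tert-butoxide, CC(C)(C)[O-].[K+] (potassium kept only in intermediate 26)
Why: Proposed new method: tert-butoxide reversibly deprotonates the C4 methylene between the C3 ketone and the C5 enol ether, the trienolate 26 (charge shared by O3, C4, C6 and O7) attacks the C1 ester carbonyl through C6, the vinylic carbon alpha to the cinnamoyl ketone, methoxide leaves to give enedione 27, and loss of the C6 and C2 protons by enolisation turns 27 irreversibly into the phenoxide of 28. The closest known reaction types are the base-induced Claisen cyclisation of free 3,5,7-triketo esters to acylphloroglucinols and the Lacey-Dieckmann closure, in which a stabilised 1,3-dicarbonyl enolate also acylates itself with a plain ester; not yet shown is a chain whose middle carbonyl is fixed as a methyl enol ether and whose C2 bears a branched alkyl group. The only ring closed is the six-membered carbocycle C1 to C6, formed in the 6-(enolexo)-exo-trig mode and aromatised in the same operation. No lasting stereocentre arises, since C2 and C6 of 27 end as sp2 ring carbons, and the (R) centre is beta to every carbonyl group, cannot enolise and is simply carried through. The step needs C-acylation at C6 in preference to aldol attack of C2 on C7, Michael attack of C4 on C9 and oxygen cyclisation: the aldol adduct would hold a quaternary C2 at a deactivated vinylogous-ester carbonyl and can only revert, the Michael adduct of a stabilised carbanion is likewise reversible, and the methyl cap takes away the C5 oxygen that a 2-pyranone would require, so that aromatisation is the single irreversible exit. About one equivalent of base with tert-butanol as proton shuttle is chosen so that the unproductive C2 enolate, in which the ester is switched off, keeps exchanging with 26 instead of being locked in as a dianion, and the position of the enol ether decides which ring oxygen ends up methylated.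

**Step 17**
Reactants: 28 tris-TIPS derivative of the target
Product: 29 target
Conditions: n-Bu4NF/AcOH (1:1, 3.6 equiv), THF, 0 °C
Reagents that add atoms: none
Why: Fluoride cleavage of aryl silyl ethers is fast, and the acetic acid buffer keeps the liberated phenols protonated so that the 2'-hydroxychalcone should not close to the flavanone and the 4-hydroxystyrene never meets strong acid.

**Compound list**
1 | 4-bromophenol | Oc1ccc(Br)cc1 | starting material
2 | (4-bromophenoxy)triisopropylsilane | CC(C)[Si](Oc1ccc(Br)cc1)(C(C)C)C(C)C | intermediate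
3 | 6-bromohex-1-ene | C=CCCCCBr | starting material
4 | [4-(triisopropylsilyloxy)phenyl]magnesium bromide | CC(C)[Si](Oc1ccc([Mg]Br)cc1)(C(C)C)C(C)C | intermediate
5 | 6-[4-(triisopropylsilyloxy)phenyl]hex-1-ene | C=CCCCCc1ccc(O[Si](C(C)C)(C(C)C)C(C)C)cc1 | intermediate
6 | methyl acrylate | C=CC(=O)OC | starting material
7 | methyl (E)-7-[4-(triisopropylsilyloxy)phenyl]hept-2-enoate | COC(=O)/C=C/CCCCc1ccc(O[Si](C(C)C)(C(C)C)C(C)C)cc1 | intermediate
8 | (E)-7-[4-(triisopropylsilyloxy)phenyl]hept-2-en-1-ol | OC/C=C/CCCCc1ccc(O[Si](C(C)C)(C(C)C)C(C)C)cc1 | intermediate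
9 | (E)-7-[4-(triisopropylsilyloxy)phenyl]hept-2-enyl methyl carbonate | COC(=O)OC/C=C/CCCCc1ccc(O[Si](C(C)C)(C(C)C)C(C)C)cc1 | intermediate
10 | tert-butyl methyl malonate | COC(=O)CC(=O)OC(C)(C)C | starting material
11 | tert-butyl methyl 2-[(3R)-7-[4-(triisopropylsilyloxy)phenyl]hept-1-en-3-yl]malonate | COC(=O)C(C(=O)OC(C)(C)C)[C@@H](C=C)CCCCc1ccc(O[Si](C(C)C)(C(C)C)C(C)C)cc1 | intermediate
12 | 4-hydroxybenzaldehyde | O=Cc1ccc(O)cc1 | starting material
13 | 4-(triisopropylsilyloxy)benzaldehyde | O=Cc1ccc(O[Si](C(C)C)(C(C)C)C(C)C)cc1 | intermediate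
14 | 4-(triisopropylsilyloxy)styrene | C=Cc1ccc(O[Si](C(C)C)(C(C)C)C(C)C)cc1 | intermediate
15 | tert-butyl methyl 2-[(1E,3R)-1,7-bis[4-(triisopropylsilyloxy)phenyl]hept-1-en-3-yl]malonate | COC(=O)C(C(=O)OC(C)(C)C)[C@@H](/C=C/c1ccc(O[Si](C(C)C)(C(C)C)C(C)C)cc1)CCCCc1ccc(O[Si](C(C)C)(C(C)C)C(C)C)cc1 | intermediate
16 | methyl trimethylsilyl 2-[(1E,3R)-1,7-bis[4-(triisopropylsilyloxy)phenyl]hept-1-en-3-yl]malonate | COC(=O)C(C(=O)O[Si](C)(C)C)[C@@H](/C=C/c1ccc(O[Si](C(C)C)(C(C)C)C(C)C)cc1)CCCCc1ccc(O[Si](C(C)C)(C(C)C)C(C)C)cc1 | intermediate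
17 | 2-[(1E,3R)-1,7-bis[4-(triisopropylsilyloxy)phenyl]hept-1-en-3-yl]malonic acid monomethyl ester | COC(=O)C(C(=O)O)[C@@H](/C=C/c1ccc(O[Si](C(C)C)(C(C)C)C(C)C)cc1)CCCCc1ccc(O[Si](C(C)C)(C(C)C)C(C)C)cc1 | intermediate
18 | methyl 2-(chlorocarbonyl)-2-[(1E,3R)-1,7-bis[4-(triisopropylsilyloxy)phenyl]hept-1-en-3-yl]acetate | COC(=O)C(C(Cl)=O)[C@@H](/C=C/c1ccc(O[Si](C(C)C)(C(C)C)C(C)C)cc1)CCCCc1ccc(O[Si](C(C)C)(C(C)C)C(C)C)cc1 | intermediate
19 | (E)-4-methoxypent-3-en-2-one | CO/C(C)=C/C(C)=O | starting material
20 | lithium (E)-4-methoxypenta-1,3-dien-2-olate | CO/C(C)=C/C(=C)O[Li] | intermediate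
21 | (E)-1-hydroxy-5-methoxy-1-[4-(triisopropylsilyloxy)phenyl]hex-4-en-3-one (racemic) | CO/C(C)=C/C(=O)CC(O)c1ccc(O[Si](C(C)C)(C(C)C)C(C)C)cc1 | intermediate
22 | (E)-5-methoxy-3-oxo-1-[4-(triisopropylsilyloxy)phenyl]hex-4-enyl methanesulfonate (racemic) | CO/C(C)=C/C(=O)CC(OS(C)(=O)=O)c1ccc(O[Si](C(C)C)(C(C)C)C(C)C)cc1 | intermediate
23 | (1E,4E)-5-methoxy-1-[4-(triisopropylsilyloxy)phenyl]hexa-1,4-dien-3-one | CO/C(C)=C/C(=O)/C=C/c1ccc(O[Si](C(C)C)(C(C)C)C(C)C)cc1 | intermediate
24 | (5E)-2-methoxy-4-(trimethylsilyloxy)-6-[4-(triisopropylsilyloxy)phenyl]hexa-1,3,5-triene | C=C(OC)C=C(O[Si](C)(C)C)/C=C/c1ccc(O[Si](C(C)C)(C(C)C)C(C)C)cc1 | intermediate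
25 | methyl (5E,8E)-2-[(1E,3R)-1,7-bis[4-(triisopropylsilyloxy)phenyl]hept-1-en-3-yl]-5-methoxy-3,7-dioxo-9-[4-(triisopropylsilyloxy)phenyl]nona-5,8-dienoate | COC(=O)C([C@@H](/C=C/c1ccc(O[Si](C(C)C)(C(C)C)C(C)C)cc1)CCCCc1ccc(O[Si](C(C)C)(C(C)C)C(C)C)cc1)C(=O)C/C(OC)=C\C(=O)/C=C/c1ccc(O[Si](C(C)C)(C(C)C)C(C)C)cc1 | intermediate
26 | potassium trienolate of 25 (deprotonated at C4, drawn as the C7 enolate) | COC(=O)C([C@@H](/C=C/c1ccc(O[Si](C(C)C)(C(C)C)C(C)C)cc1)CCCCc1ccc(O[Si](C(C)C)(C(C)C)C(C)C)cc1)C(=O)C=C(OC)C=C([O-])/C=C/c1ccc(O[Si](C(C)C)(C(C)C)C(C)C)cc1.[K+] | intermediate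
27 | 5-methoxycyclohex-4-ene-1,3-dione bearing the (1E,3R)-diarylheptenyl group at C2 and the 4-(triisopropylsilyloxy)cinnamoyl group at C6 (keto tautomer of 28) | COC1=CC(=O)C([C@@H](/C=C/c2ccc(O[Si](C(C)C)(C(C)C)C(C)C)cc2)CCCCc2ccc(O[Si](C(C)C)(C(C)C)C(C)C)cc2)C(=O)C1C(=O)/C=C/c1ccc(O[Si](C(C)C)(C(C)C)C(C)C)cc1 | intermediate
28 | (E)-1-{3-[(1E,3R)-1,7-bis[4-(triisopropylsilyloxy)phenyl]hept-1-en-3-yl]-2,4-dihydroxy-6-methoxyphenyl}-3-[4-(triisopropylsilyloxy)phenyl]prop-2-en-1-one | COc1cc(O)c([C@@H](/C=C/c2ccc(O[Si](C(C)C)(C(C)C)C(C)C)cc2)CCCCc2ccc(O[Si](C(C)C)(C(C)C)C(C)C)cc2)c(O)c1C(=O)/C=C/c1ccc(O[Si](C(C)C)(C(C)C)C(C)C)cc1 | intermediate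
29 | (E)-1-{3-[(1E,3R)-1,7-bis(4-hydroxyphenyl)hept-1-en-3-yl]-2,4-dihydroxy-6-methoxyphenyl}-3-(4-hydroxyphenyl)prop-2-en-1-one | COc1cc(O)c([C@@H](/C=C/c2ccc(O)cc2)CCCCc2ccc(O)cc2)c(O)c1C(=O)/C=C/c1ccc(O)cc1 | target

Total step count: 17.
Longest linear sequence: 12 steps from 4-bromophenol (steps 1 to 6, 9 to 11, 15 to 17).

**Steps most likely to fail**

Step 16.
- What may go wrong: the doubly stabilised enolate may be too weak a nucleophile for a hindered methyl ester. The base may settle on C2 and so switch the ester off. C4 may add in Michael fashion to the cinnamoyl beta-carbon. The new 2'-hydroxychalcone may drift to the flavanone on long exposure to base.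
- Fallback: it relies on the known cyclisation of unmasked chains and moves the methylation behind the ring closure. It sets out from 25 and comes back to the route at 29.
- Dilute aqueous HCl in THF hydrolyses the vinylogous ester of 25 to the free 3,5,7-triketo ester F1.
- Mg(OMe)2 in MeOH/THF brings about the established Claisen cyclisation of such triketo esters to the 2',4',6'-trihydroxychalcone F2.
- One equivalent of TBSCl with imidazole silylates the most acidic hydroxyl, the one para to the acyl group that cannot chelate, to give silyl ether F3.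
- A Mitsunobu methylation (MeOH, PPh3, DIAD) should then take the less hindered of the two ortho hydroxyls, the one next to the ring CH, to give methyl ether F4, while the other stays chelated.
- The buffered fluoride of step 17 removes all four silyl groups and gives 29.

Step 15.
- What may go wrong: the neutral silyl dienol ether may react too slowly with the alpha-branched acid chloride. Adventitious HCl may hydrolyse the diene or the enol ether. Compound 18 may lose HCl to a ketene that oligomerises.
- Fallback: it replaces the neutral nucleophile by a metal dienolate and the chloride by a milder acyl donor, as known from the gamma-acylation of dioxinone and other beta-alkoxy dienolates. It sets out from 17 and 23 and comes back at 25.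
- Acid 17 and 1,1'-carbonyldiimidazole in THF give acyl imidazolide F5.
- Dienone 23 (two equivalents, since the more acidic product consumes one equivalent of dienolate) is deprotonated at the gamma-methyl with LiN(SiMe3)2 in THF at -78 °C.
- F5 is added, and an acetic acid quench should give 25.

Step 9.
- What may go wrong: the allylically branched alkene may enter the catalytic cycle too slowly, so that the styrene is used up by homodimerisation and the catalyst decays.
- Fallback: it forms the aryl-vinyl single bond instead of the double bond. It sets out from 2 and 11 and comes back at 15.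
- The Grignard reagent 4, made from 2 as in step 2, is quenched with B(OMe)3 and hydrolysed to 4-(triisopropylsilyloxy)phenylboronic acid F6.
- An oxidative Heck arylation of 11 with F6 follows (Pd(OAc)2 with 1,2-bis(phenylsulfinyl)ethane, benzoquinone, AcOH, dioxane, rt).
- A malonate carbonyl can chelate the alkylpalladium intermediate, which should steer beta-hydride elimination to the benzylic side and give E-styrene 15 without disturbing the allylic stereocentre.

**Further compounds**
F1 | step 16 | methyl (8E)-2-[(1E,3R)-1,7-bis[4-(triisopropylsilyloxy)phenyl]hept-1-en-3-yl]-3,5,7-trioxo-9-[4-(triisopropylsilyloxy)phenyl]non-8-enoate | COC(=O)C([C@@H](/C=C/c1ccc(O[Si](C(C)C)(C(C)C)C(C)C)cc1)CCCCc1ccc(O[Si](C(C)C)(C(C)C)C(C)C)cc1)C(=O)CC(=O)CC(=O)/C=C/c1ccc(O[Si](C(C)C)(C(C)C)C(C)C)cc1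
F2 | step 16 | (E)-1-{3-[(1E,3R)-1,7-bis[4-(triisopropylsilyloxy)phenyl]hept-1-en-3-yl]-2,4,6-trihydroxyphenyl}-3-[4-(triisopropylsilyloxy)phenyl]prop-2-en-1-one | Oc1cc(O)c([C@@H](/C=C/c2ccc(O[Si](C(C)C)(C(C)C)C(C)C)cc2)CCCCc2ccc(O[Si](C(C)C)(C(C)C)C(C)C)cc2)c(O)c1C(=O)/C=C/c1ccc(O[Si](C(C)C)(C(C)C)C(C)C)cc1
F3 | step 16 | 4'-O-tert-butyldimethylsilyl ether of F2 | Oc1cc(O[Si](C)(C)C(C)(C)C)c([C@@H](/C=C/c2ccc(O[Si](C(C)C)(C(C)C)C(C)C)cc2)CCCCc2ccc(O[Si](C(C)C)(C(C)C)C(C)C)cc2)c(O)c1C(=O)/C=C/c1ccc(O[Si](C(C)C)(C(C)C)C(C)C)cc1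
F4 | step 16 | 6'-O-methyl ether of F3 | COc1cc(O[Si](C)(C)C(C)(C)C)c([C@@H](/C=C/c2ccc(O[Si](C(C)C)(C(C)C)C(C)C)cc2)CCCCc2ccc(O[Si](C(C)C)(C(C)C)C(C)C)cc2)c(O)c1C(=O)/C=C/c1ccc(O[Si](C(C)C)(C(C)C)C(C)C)cc1
F5 | step 15 | methyl 2-(imidazole-1-carbonyl)-2-[(1E,3R)-1,7-bis[4-(triisopropylsilyloxy)phenyl]hept-1-en-3-yl]acetate | COC(=O)C(C(=O)n1ccnc1)[C@@H](/C=C/c1ccc(O[Si](C(C)C)(C(C)C)C(C)C)cc1)CCCCc1ccc(O[Si](C(C)C)(C(C)C)C(C)C)cc1
F6 | step 9 | 4-(triisopropylsilyloxy)phenylboronic acid | OB(O)c1ccc(O[Si](C(C)C)(C(C)C)C(C)C)cc1
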